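Z, the second partner, is the reagent I keep the books on.

| flask | L | Z | time |
|---|---|---|---|
| green | 80.0 mM | 88.0 mM |  |
| violet | 48.0 mM | 56.0 mM |  |
| red | 80.0 mM | 44.0 mM |  |
| blue | 80.0 mM | 19.0 mM | 8.1 min |

- green run (time / min: [X] / mM): 0.29: 10.14; 0.88: 23.90; 1.7: 34.98; 2.7: 42.25; 3.8: 47.04; 5.1: 51.19; 6.5: 54.48; 8.1: 56.68
- violet run (time / min: [X] / mM): 0.29: 4.72; 0.88: 11.53; 1.7: 18.09; 2.7: 22.82; 3.8: 26.56; 5.1: 28.85; 6.5: 31.29; 8.1: 33.41
- red run (time / min: [X] / mM): 0.29: 6.38; 0.88: 14.69; 1.7: 21.24; 2.7: 25.92; 3.8: 28.80; 5.1: 31.27; 6.5: 33.34; 8.1: 34.91

(standard deviation of a reading: 0.2 mM)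

- Overall: L + Z -> X.
- Constant volume, constant temperature.
- The analysis sees a species whether free or bound.
- "The second partner" is Z.
- An order is taken over about fifteen percent of the charge, up and down.

- order of the initial rate in [L], near the charge of the green run, the rate being that where two percent of its L are X (one fixed amount of X, the same in the runs compared)
- order of the initial rate in [Z], near the charge of the green run, the rate being that where two percent of its L are X
- the violet run starts with 32.0 mM less of L and of Z than the green run, and with no X. Compared where both hold the same amount of L, once fifteen percent of what the violet run was charged with has turned into X, is the violet run faster, slower or alike (within a tenth)?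
- X in the blue run at 8.1 min, as a share of the L charged

In the blue run Z is the limiting reagent: 19.0 mM is less than the 80.0 mM of L. One Z goes into each X, so X can reach at most 23.8 % of the L charged. The balance is simple: Z left, free or bound, is Z charged minus X. What I need is how fast that balance empties.

The red run charges the same L as the blue run, so at equal X the two hold equal L. Over its first 0.29 min, the red run makes X at 22.0 mM min⁻¹ with about 40.8 mM of Z left. That is 0.539 min⁻¹. If Z decays at that pace, the blue run holds 0.241 mM of Z at 8.1 min, and X stands at 23.4 %.

This link is weak, because that pace was read up to 6.38 mM of X, and the blue run ends with more X than that. So I read the red run where X is about 18.0 mM. There X rises at 7.99 mM min⁻¹ with 26.0 mM of Z left, which gives 0.307 min⁻¹, slower than before. This reading, the rate of X divided by the Z left at a stated amount of X, is my turnover of Z, a pseudo-first-order constant. Applied to the whole blue run, it leaves 1.58 mM of Z, so I commit to 21.8 %.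

The forecast says 0.9 for the order in L, 0.6 for the order in Z, faster for the violet run, and 20.8 % for the blue run, lower than mine. Its grounds start from the green and violet runs at equal L: “The loss is therefore not simple bimolecular depletion”.

The flask gives 1.0 for L, 0.71 for Z, faster for the violet run, and 21.7 % for the blue run. The order in Z is where the forecast parts from it, lying lower.

    L + Z → X + Q (10.98 M⁻¹ min⁻¹)
    Z + Q ⇌ ZQ, settled at all times (147.0 M⁻¹)
    2 Z ⇌ Z2, settled at all times (9.190 M⁻¹)

In the blue run, L + Z → X + Q ran for the whole 8.1 min while part of the Q made held Z as ZQ, and the 1.66 mM of Z left at the end, free and bound together, means a turnover of 0.301 min⁻¹ over the run. In the red run, X comes to half of the L charged at 18.5 min, with 4.00 mM of Z left, and the turnover over that time is 0.129 min⁻¹.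

(The runs are simulated from invented constants, and the scatter is random.)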